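## Retrosynthetic overview

1. Target ⇐ removal of two ring-B allyl ethers ⇐ flavan ⇐ C4 deoxygenation (through an ortho-quinone methide) of a (2S)-5-hydroxy-8-prenylflavanone.
2. 8-Prenyl-5-hydroxyflavanone ⇐ para-Claisen–Cope shift of a 5-O-prenyl ether (O5 → C6 → C8). The prenyl ether protects the 5-OH during ring closure and is also the source of the C8 side chain, so the regiochemistry is fixed.
3. (2S)-5-Prenyloxyflavanone ⇐ catalytic enantioselective 6-endo oxa-Michael closure of the 2'-hydroxychalcone, the chalcone → flavanone reaction that chalcone isomerase performs. This is the only ring formed, and it sets C2.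
4. Chalcone ⇐ Claisen–Schmidt condensation of 2'-hydroxy-4'-methoxy-6'-prenyloxyacetophenone with 2,4-bis(allyloxy)benzaldehyde, each made by O-alkylation of a catalogue phenol.
5. Ring order: rings A and B are bought; ring C is closed once (O1–C2 bond), then the C4 carbonyl is removed as in the natural flavanone → flavan reduction.

Assumption: the quinidine-derived thiourea is taken to give the (2S)-flavanone in step 4; the sense is checked by CD on the first run and the quinine-derived pseudoenantiomer is used if it is the reverse.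

## Route

Step 1
Reactants: 1 1-(2,6-dihydroxy-4-methoxyphenyl)ethanone + 2 prenyl bromide (1-bromo-3-methylbut-2-ene)
Product: 3 1-[2-hydroxy-4-methoxy-6-(3-methylbut-2-enyloxy)phenyl]ethanone
Conditions: K2CO3, acetone, reflux
Reagents that add atoms: prenyl bromide 2, CC(C)=CCBr
Why: Williamson O-alkylation in which only the phenol not hydrogen-bonded to the acetyl group reacts readily, so after one prenylation the remaining chelated OH is deactivated and the mono-ether results, with K2CO3 in acetone favouring O- over C-alkylation; no stereocentre is formed.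

Step 2
Reactants: 4 2,4-dihydroxybenzaldehyde + 5 allyl bromide (3-bromoprop-1-ene)
Product: 6 2,4-bis(prop-2-enyloxy)benzaldehyde
Conditions: K2CO3, DMF, 60 °C
Reagents that add atoms: allyl bromide 5, C=CCBr
Why: Double Williamson etherification in which excess allyl bromide in warm DMF also alkylates the chelated 2-OH, the allyl ethers being chosen because they survive KOH, Eu(fod)3 and NaBH4 and come off under neutral conditions at the end; no stereocentre is formed.

Step 3
Reactants: 3 1-[2-hydroxy-4-methoxy-6-(3-methylbut-2-enyloxy)phenyl]ethanone + 6 2,4-bis(prop-2-enyloxy)benzaldehyde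
Product: 8 (E)-3-[2,4-bis(allyloxy)phenyl]-1-[2-hydroxy-4-methoxy-6-(3-methylbut-2-enyloxy)phenyl]prop-2-en-1-one, via aldol adduct 7 (not isolated)
Conditions: KOH, EtOH/H2O, 0 °C → rt; then AcOH, 0 °C
Reagents that add atoms: none
Why: Claisen–Schmidt condensation (aldol addition, then E1cB dehydration) gives the conjugated E-enone, which is held as its open-chain phenolate in strong base while all ether groups are base-stable; the carbinol centre of 7 is lost on dehydration.

Step 4
Reactants: 8 (E)-3-[2,4-bis(allyloxy)phenyl]-1-[2-hydroxy-4-methoxy-6-(3-methylbut-2-enyloxy)phenyl]prop-2-en-1-one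
Product: 9 (2S)-2-[2,4-bis(allyloxy)phenyl]-7-methoxy-5-(3-methylbut-2-enyloxy)chroman-4-one
Conditions: 9-amino(9-deoxy)epi-quinidine 3,5-bis(trifluoromethyl)phenyl thiourea (10 mol %), PhMe, 4 Å MS, 0 °C → rt
Reagents that add atoms: none
Why: Catalytic asymmetric intramolecular oxa-Michael addition (6-endo-trig), the chalcone → flavanone closure of chalcone isomerase, in which the quinuclidine nitrogen activates the single free 2'-OH while the thiourea hydrogen-bonds the enone carbonyl, so the phenoxide adds to one face of the β-carbon and C2 is set as S under catalyst control, the closure being regiospecific because the other ortho oxygen is blocked as the prenyl ether.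

Step 5
Reactants: 9 (2S)-2-[2,4-bis(allyloxy)phenyl]-7-methoxy-5-(3-methylbut-2-enyloxy)chroman-4-one
Product: 12 (2S)-2-[2,4-bis(allyloxy)phenyl]-5-hydroxy-7-methoxy-8-(3-methylbut-2-enyl)chroman-4-one, via ortho-dienone 10 (not isolated), via para-dienone 11 (not isolated)
Conditions: Eu(fod)3 (10 mol %), CHCl3, 60 °C
Reagents that add atoms: none
Why: Lewis-acid-catalysed para-Claisen–Cope rearrangement in which Eu(fod)3 chelated between C4=O and O5 triggers the [3,3] shift of the prenyl ether to C6 (10), a second [3,3] (Cope) shift carries the group to C8 as a linear prenyl unit (11), and enolisation gives the chelated 5-phenol, with C2 uninvolved and the neutral 60 °C conditions not opening the flavanone.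

Step 6
Reactants: 12 (2S)-2-[2,4-bis(allyloxy)phenyl]-5-hydroxy-7-methoxy-8-(3-methylbut-2-enyl)chroman-4-one
Product: 15 (2S)-2-[2,4-bis(allyloxy)phenyl]-7-methoxy-8-(3-methylbut-2-enyl)chroman-5-ol, via ethyl carbonate 13 (not isolated), via ortho-quinone methide 14 (not isolated)
Conditions: ClCO2Et, Et3N, THF, 0 °C; then NaBH4, H2O, 0 °C → rt
Reagents that add atoms: none
Why: Reductive deoxygenation of an ortho-acylphenol through its ethyl carbonate, in which NaBH4 reduces C4=O, the carbonate moves to the new alkoxide and is expelled by the 5-phenoxide to give ortho-quinone methide 14, and a second hydride adds at C4; the conditions are acid-free, spare the allyl and prenyl groups and do not touch C2.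

Step 7
Reactants: 15 (2S)-2-[2,4-bis(allyloxy)phenyl]-7-methoxy-8-(3-methylbut-2-enyl)chroman-5-ol
Product: 16 4-[(2S)-5-hydroxy-7-methoxy-8-(3-methylbut-2-enyl)chroman-2-yl]benzene-1,3-diol
Conditions: Pd(PPh3)4 (5 mol %), morpholine, THF, rt
Reagents that add atoms: none
Why: Tsuji–Trost deallylation in which zerovalent palladium ionises the two aryl allyl ethers to π-allyl complexes that morpholine traps, leaving the non-allylic prenyl side chain, the benzylic C2–O bond and the C2 configuration untouched under neutral conditions.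

## Compound list

1 | 1-(2,6-dihydroxy-4-methoxyphenyl)ethanone | CC(=O)c1c(O)cc(OC)cc1O | starting material
2 | prenyl bromide (1-bromo-3-methylbut-2-ene) | CC(C)=CCBr | starting material
3 | 1-[2-hydroxy-4-methoxy-6-(3-methylbut-2-enyloxy)phenyl]ethanone | CC(=O)c1c(O)cc(OC)cc1OCC=C(C)C | intermediate
4 | 2,4-dihydroxybenzaldehyde | O=Cc1ccc(O)cc1O | starting material
5 | allyl bromide (3-bromoprop-1-ene) | C=CCBr | starting material
6 | 2,4-bis(prop-2-enyloxy)benzaldehyde | O=Cc1ccc(OCC=C)cc1OCC=C | intermediate
7 | 3-[2,4-bis(allyloxy)phenyl]-3-hydroxy-1-[2-hydroxy-4-methoxy-6-(3-methylbut-2-enyloxy)phenyl]propan-1-one (racemic aldol adduct) | COc1cc(O)c(C(=O)CC(O)c2ccc(OCC=C)cc2OCC=C)c(OCC=C(C)C)c1 | intermediate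
8 | (E)-3-[2,4-bis(allyloxy)phenyl]-1-[2-hydroxy-4-methoxy-6-(3-methylbut-2-enyloxy)phenyl]prop-2-en-1-one | COc1cc(O)c(C(=O)/C=C/c2ccc(OCC=C)cc2OCC=C)c(OCC=C(C)C)c1 | intermediate
9 | (2S)-2-[2,4-bis(allyloxy)phenyl]-7-methoxy-5-(3-methylbut-2-enyloxy)chroman-4-one | COc1cc(OCC=C(C)C)c2c(c1)O[C@H](c1ccc(OCC=C)cc1OCC=C)CC2=O | intermediate
10 | (2S)-2-[2,4-bis(allyloxy)phenyl]-7-methoxy-6-(2-methylbut-3-en-2-yl)-2,3-dihydro-6H-chromene-4,5-dione (ortho-dienone, C6 unassigned) | COC1=CC2=C(C(=O)C1C(C)(C)C=C)C(=O)C[C@@H](c1ccc(OCC=C)cc1OCC=C)O2 | intermediate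
11 | (2S)-2-[2,4-bis(allyloxy)phenyl]-7-methoxy-8-(3-methylbut-2-enyl)-2,3-dihydro-8H-chromene-4,5-dione (para-dienone, C8 unassigned) | COC1=CC(=O)C2=C(C1CC=C(C)C)O[C@H](c1ccc(OCC=C)cc1OCC=C)CC2=O | intermediate
12 | (2S)-2-[2,4-bis(allyloxy)phenyl]-5-hydroxy-7-methoxy-8-(3-methylbut-2-enyl)chroman-4-one | COc1cc(O)c2c(c1CC=C(C)C)O[C@H](c1ccc(OCC=C)cc1OCC=C)CC2=O | intermediate
13 | (2S)-2-[2,4-bis(allyloxy)phenyl]-7-methoxy-8-(3-methylbut-2-enyl)-4-oxochroman-5-yl ethyl carbonate | COc1cc(OC(=O)OCC)c2c(c1CC=C(C)C)O[C@H](c1ccc(OCC=C)cc1OCC=C)CC2=O | intermediate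
14 | (2S)-2-[2,4-bis(allyloxy)phenyl]-7-methoxy-8-(3-methylbut-2-enyl)-2,3-dihydro-5H-chromen-5-one (ortho-quinone methide, C4=C4a) | COC1=CC(=O)C2=CC[C@@H](c3ccc(OCC=C)cc3OCC=C)OC2=C1CC=C(C)C | intermediate
15 | (2S)-2-[2,4-bis(allyloxy)phenyl]-7-methoxy-8-(3-methylbut-2-enyl)chroman-5-ol | COc1cc(O)c2c(c1CC=C(C)C)O[C@H](c1ccc(OCC=C)cc1OCC=C)CC2 | intermediate
16 | 4-[(2S)-5-hydroxy-7-methoxy-8-(3-methylbut-2-enyl)chroman-2-yl]benzene-1,3-diol | COc1cc(O)c2c(c1CC=C(C)C)O[C@H](c1ccc(O)cc1O)CC2 | target

## Step count and risks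

Total steps: 7. Longest linear sequence: 6 (steps 1, 3, 4, 5, 6, 7 from acetophenone 1); step 2 is a one-step side branch.

The three steps most likely to fail:

**Step 4 (enantioselectivity of the ring closure).** The electron-rich ring B makes the enone a poor acceptor, and the amine catalyst can also promote the retro-reaction, so the ee may be moderate. A first remedy inside the route is to stop at full conversion and recrystallise 9 or the well-crystallising chelated phenol 12. The fallback sets out from chalcone 8. It is closed without stereocontrol (NaOAc, EtOH, reflux) to the racemic flavanone F1. This is resolved kinetically by asymmetric transfer hydrogenation with RuCl(p-cymene)[(R,R)-TsDPEN] in HCO2H/Et3N. The (2R) enantiomer is reduced to the cis-(2R,4R)-flavan-4-ol F2, and the unreduced (2S) ketone (at most 50 %) is separated by chromatography. The fallback comes back to the route at compound 9.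

**Step 5 (regiochemistry of the prenyl shift).** The rearrangement may stop at the rearomatised 6-(1,1-dimethylallyl) isomer or give mixtures. The fallback sets out from compound 3 and moves the prenyl shift ahead of ring formation. Thermal para-Claisen–Cope rearrangement (PhNEt2, 200 °C), at a stage with no stereocentre to endanger, gives the C-prenylated acetophenone F3. The less hindered phenol (remote from the prenyl group) is protected with MOMCl/iPr2NEt (CH2Cl2, 0 °C) to give the mono-MOM ether F4. Claisen–Schmidt condensation with aldehyde 6 (KOH, EtOH) gives the chalcone F5. The step 4 conditions close it through the only free phenol to the 5-O-MOM flavanone F6. Mild acid (HCl, MeOH, rt) removes the peri MOM group, and the fallback comes back to the route at compound 12.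

**Step 6 (carbonyl removal without opening the flavanone).** Et3N and aqueous NaBH4 could open the flavanone by retro-oxa-Michael before the ketone is reduced, eroding the ee, or the carbonate could fail to form on the chelated phenol. The fallback sets out from compound 12. Condensation with TsNHNH2 (EtOH, 60 °C) gives the tosylhydrazone F7. Reduction with catecholborane (CHCl3, 0 °C) followed by NaOAc·3H2O at reflux (Kabalka deoxygenation) extrudes sulfinate and nitrogen to leave the C4 methylene. The fallback comes back to the route at compound 15.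

## Further compounds

F1 | step 4 | rac-2-[2,4-bis(allyloxy)phenyl]-7-methoxy-5-(3-methylbut-2-enyloxy)chroman-4-one | COc1cc(OCC=C(C)C)c2c(c1)OC(c1ccc(OCC=C)cc1OCC=C)CC2=O
F2 | step 4 | (2R,4R)-2-[2,4-bis(allyloxy)phenyl]-7-methoxy-5-(3-methylbut-2-enyloxy)chroman-4-ol | COc1cc(OCC=C(C)C)c2c(c1)O[C@@H](c1ccc(OCC=C)cc1OCC=C)C[C@H]2O
F3 | step 5 | 1-[2,6-dihydroxy-4-methoxy-3-(3-methylbut-2-enyl)phenyl]ethanone | CC(=O)c1c(O)cc(OC)c(CC=C(C)C)c1O
F4 | step 5 | 1-[2-hydroxy-4-methoxy-6-(methoxymethoxy)-3-(3-methylbut-2-enyl)phenyl]ethanone | CC(=O)c1c(OCOC)cc(OC)c(CC=C(C)C)c1O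
F5 | step 5 | (E)-3-[2,4-bis(allyloxy)phenyl]-1-[2-hydroxy-4-methoxy-6-(methoxymethoxy)-3-(3-methylbut-2-enyl)phenyl]prop-2-en-1-one | COCOc1cc(OC)c(CC=C(C)C)c(O)c1C(=O)/C=C/c1ccc(OCC=C)cc1OCC=C
F6 | step 5 | (2S)-2-[2,4-bis(allyloxy)phenyl]-7-methoxy-5-(methoxymethoxy)-8-(3-methylbut-2-enyl)chroman-4-one | COCOc1cc(OC)c(CC=C(C)C)c2c1C(=O)C[C@@H](c1ccc(OCC=C)cc1OCC=C)O2
F7 | step 6 | (2S)-2-[2,4-bis(allyloxy)phenyl]-5-hydroxy-7-methoxy-8-(3-methylbut-2-enyl)chroman-4-one 4-tosylhydrazone | COc1cc(O)c2c(c1CC=C(C)C)O[C@H](c1ccc(OCC=C)cc1OCC=C)CC2=NNS(=O)(=O)c1ccc(C)cc1
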